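**Retrosynthetic overview**
1. Target ⇒ C12–C13 bond and the C12 carbinol by a catalyst-controlled Morita–Baylis–Hillman coupling of a C12 aldehyde (decalin complete) with furan-2(5H)-one; this is the last C–C bond and the new method.
2. Decalin ⇒ one cationic cascade from an acyclic (2R,3R)-epoxy triene: ring A closes first (C5=C10 alkene opens the epoxide at C4), ring B second (allylsilane carbon C9 onto C10); this sets C4, C5, C9, C10 and the exocyclic methylene.
3. Epoxide ⇒ primary-amine (iminium) catalysed asymmetric epoxidation of an (E)-α-methyl enal; first stereocentres (C3, C4), selective for the enal over the other alkenes.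
4. Trienal ⇒ Wittig enal formation and two orthoester Claisen rearrangements (both trisubstituted alkenes) from (2-bromoallyl)trimethylsilane, 3-silyloxypropanal and isopropenylmagnesium bromide.

Assumption: the SMILES is taken literally. It places the C4 methyl axial on the face of the C10 methyl and the C4 CH2OH equatorial, i.e. (3R,4S,5S,9R,10S,12R) (the C4 epimer of the andrographolide pattern); the route is built for exactly this isomer.

Labels: labdane numbering is used for ring and chain carbons alike. C3 = ring carbinol, C4 = quaternary carbon (CH3 and CH2OH), C5/C10 = ring fusion, C8 = carbon of the exocyclic C8=C17H2, C9 = carbon bearing the side chain, C11 = side-chain CH2, C12 = side-chain carbinol, C13–C16 = butenolide.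

**Route**

Step 1
Reactants: 1 (2-bromoallyl)trimethylsilane; 2 3-[(tert-butyldimethylsilyl)oxy]propanal
Product: 4 rac-5-[(tert-butyldimethylsilyl)oxy]-2-[(trimethylsilyl)methyl]pent-1-en-3-ol, via Grignard reagent 3 (not isolated)
Conditions: 1, Mg turnings, BrCH2CH2Br (cat.), THF, 45 °C; then 2, −78 → 0 °C; aq. NH4Cl
Reagents that add atoms: none
Why: Grignard 1,2-addition of the 1-(silylmethyl)vinyl magnesium reagent to the aldehyde; the carbinol is racemic and is erased in step 2.

Step 2
Reactants: 4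
Product: 6 ethyl (4Z)-7-[(tert-butyldimethylsilyl)oxy]-4-[(trimethylsilyl)methyl]hept-4-enoate, via ketene acetal 5 (not isolated)
Conditions: MeC(OEt)3 (7 equiv), EtCO2H (5 mol%), 138 °C, EtOH distilled off
Reagents that add atoms: triethyl orthoacetate, CCOC(C)(OCC)OCC
Why: Johnson orthoester Claisen rearrangement through a chair with the CH2CH2OTBS group equatorial, which puts C11 trans to the new C7 chain (the descriptor is Z only because CH2SiMe3 outranks the carbon chain); the weak acid catalyst is tolerated by the allylsilane.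

Step 3
Reactants: 6
Product: 8 rac-(6Z)-9-[(tert-butyldimethylsilyl)oxy]-2-methyl-6-[(trimethylsilyl)methyl]nona-1,6-dien-3-ol, via aldehyde 7 (not isolated)
Conditions: i-Bu2AlH (1.05 equiv), CH2Cl2, −78 °C; then isopropenylmagnesium bromide (2.5 equiv), THF, −78 → 0 °C; aq. potassium sodium tartrate
Reagents that add atoms: isopropenylmagnesium bromide, C=C(C)[Mg]Br
Why: one-pot partial ester reduction and Grignard addition: the aluminium hemiacetal formed at −78 °C releases the aldehyde only as the Grignard reagent is present, giving the secondary allylic alcohol (racemic, erased in step 4).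

Step 4
Reactants: 8
Product: 10 ethyl (4E,8Z)-11-[(tert-butyldimethylsilyl)oxy]-4-methyl-8-[(trimethylsilyl)methyl]undeca-4,8-dienoate, via ketene acetal 9 (not isolated)
Conditions: MeC(OEt)3 (7 equiv), EtCO2H (5 mol%), 138 °C, EtOH distilled off
Reagents that add atoms: triethyl orthoacetate, CCOC(C)(OCC)OCC
Why: second Johnson orthoester Claisen rearrangement; the chair with the carbinol substituent equatorial gives the (E)-C5=C10 trisubstituted alkene.

Step 5
Reactants: 10
Product: 11 (4E,8Z)-11-[(tert-butyldimethylsilyl)oxy]-4-methyl-8-[(trimethylsilyl)methyl]undeca-4,8-dienal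
Conditions: i-Bu2AlH (1.05 equiv), toluene, −78 °C; aq. potassium sodium tartrate
Reagents that add atoms: none
Why: partial reduction of the ester at −78 °C stops at the aldehyde after hydrolysis of the aluminium hemiacetal.

Step 6
Reactants: 11
Product: 12 (2E,6E,10Z)-13-[(tert-butyldimethylsilyl)oxy]-2,6-dimethyl-10-[(trimethylsilyl)methyl]trideca-2,6,10-trienal
Conditions: Ph3P=C(CH3)CHO (1.5 equiv), toluene, 90 °C
Reagents that add atoms: 2-(triphenylphosphoranylidene)propanal, CC(C=O)=P(c1ccccc1)(c1ccccc1)c1ccccc1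
Why: Wittig reaction of a stabilised formyl ylide gives the (E)-α-methyl enal; the aliphatic aldehyde reacts much faster than the α-branched enal product.

Step 7
Reactants: 12
Product: 14 [(2R,3R)-3-[(3E,7Z)-10-[(tert-butyldimethylsilyl)oxy]-3-methyl-7-[(trimethylsilyl)methyl]deca-3,7-dien-1-yl]-2-methyloxiran-2-yl]methanol, via epoxy aldehyde 13 (not isolated)
Conditions: 9-amino(9-deoxy)epiquinidine·2CF3CO2H (10 mol%), 50% aq. H2O2 (2 equiv), THF, 50 °C; then MeOH, NaBH4, 0 °C
Reagents that add atoms: hydrogen peroxide, OO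
Why: iminium-activated Weitz–Scheffer epoxidation by cinchona primary-amine catalysis, as established for α-branched enals: H2O2 adds only to the iminium-activated C3=C4 bond, so the two electron-rich alkenes and the allylsilane are untouched; the catalyst selects the face and the (E)-geometry is carried into the trans epoxide, setting C3 (R) and C4 as the first stereocentres, and NaBH4 reduces the aldehyde in the same pot.

Step 8
Reactants: 14
Product: 15 tert-butyl{[(2R,3R)-3-[(3E,7Z)-10-[(tert-butyldimethylsilyl)oxy]-3-methyl-7-[(trimethylsilyl)methyl]deca-3,7-dien-1-yl]-2-methyloxiran-2-yl]methoxy}diphenylsilane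
Conditions: TBDPSCl (1.2 equiv), imidazole (2.5 equiv), CH2Cl2, 0 °C → rt
Reagents that add atoms: tert-butyl(chloro)diphenylsilane, CC(C)(C)[Si](Cl)(c1ccccc1)c1ccccc1
Why: standard silylation of the primary alcohol; the bulky, non-participating silyl ether is orthogonal to the primary TBS ether.

Step 9
Reactants: 15
Product: 16 (1S,2R,4aS,5R,8aS)-5-{2-[(tert-butyldimethylsilyl)oxy]ethyl}-1-{[(tert-butyldiphenylsilyl)oxy]methyl}-1,4a-dimethyl-6-methylidenedecahydronaphthalen-2-ol
Conditions: MeAlCl2 (1.5 equiv), CH2Cl2, −78 °C; Et3N/MeOH quench; aq. potassium sodium tartrate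
Reagents that add atoms: none
Why: epoxide-initiated, allylsilane-terminated cation–olefin bicyclization through a chair–chair (Stork–Eschenmoser) arrangement: the C5=C10 alkene opens the activated epoxide at C4 with inversion while the C3–O bond is untouched (equatorial 3-OH, axial CH3, equatorial CH2OTBDPS), the (E)-alkene gives the trans ring fusion at C5/C10, the C8=C9 geometry places the C9 side chain equatorial, and loss of Me3Si from the β-silyl C8 cation gives only the exocyclic methylene.

Step 10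
Reactants: 16
Product: 17 (1S,2R,4aS,5R,8aS)-1-{[(tert-butyldiphenylsilyl)oxy]methyl}-5-(2-hydroxyethyl)-1,4a-dimethyl-6-methylidenedecahydronaphthalen-2-ol
Conditions: PPTS (0.3 equiv), MeOH, 25 °C
Reagents that add atoms: none
Why: mild acid methanolysis cleaves the unhindered primary TBS ether and leaves the neopentyl TBDPS ether and the exocyclic alkene intact.

Step 11
Reactants: 17
Product: 18 2-[(1R,4aS,5S,6R,8aS)-5-{[(tert-butyldiphenylsilyl)oxy]methyl}-6-hydroxy-5,8a-dimethyl-2-methylidenedecahydronaphthalen-1-yl]acetaldehyde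
Conditions: TEMPO (10 mol%), PhI(OAc)2 (1.1 equiv), CH2Cl2, rt
Reagents that add atoms: none
Why: oxoammonium (TEMPO) oxidation is selective for the primary C12 alcohol over the hindered secondary C3 alcohol and stops at the aldehyde.

Step 12
Reactants: 18; 19 furan-2(5H)-one
Product: 20 3-{(1R)-2-[(1R,4aS,5S,6R,8aS)-5-{[(tert-butyldiphenylsilyl)oxy]methyl}-6-hydroxy-5,8a-dimethyl-2-methylidenedecahydronaphthalen-1-yl]-1-hydroxyethyl}furan-2(5H)-one
Conditions: (S)-phosphine–thiourea catalyst (20 mol%, structure under Why), 19 (3 equiv), 2-naphthol (20 mol%), THF, 0 °C → rt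
Reagents that add atoms: none
Why: Proposed new method: a catalyst-controlled Morita–Baylis–Hillman reaction of an enolisable aliphatic aldehyde with furan-2(5H)-one using a new bifunctional catalyst, 1-[3,5-bis(trifluoromethyl)phenyl]-3-[(2S)-1-(diethylphosphanyl)-3,3-dimethylbutan-2-yl]thiourea (S=C(Nc1cc(cc(c1)C(F)(F)F)C(F)(F)F)N[C@H](CP(CC)CC)C(C)(C)C); the small, strongly nucleophilic but weakly basic dialkylphosphine adds 1,4 to the lactone (so γ-deprotonation to the 2-hydroxyfuran, the usual failure with amine bases, is avoided), the thiourea holds the β-phosphonio lactone enolate and the hydrogen-bonded aldehyde in a closed arrangement in which the tert-butyl group is designed to shield the Re face, so C13 adds to the Si face of the C12 carbonyl to give 12R, and 2-naphthol shuttles the C13 proton so that E1cB loss of the phosphine restores the C13=C14 bond; the closest known reactions are phosphine–thiourea-catalysed asymmetric Morita–Baylis–Hillman reactions of aryl aldehydes with acrylates or vinyl ketones and achiral trialkylphosphine-mediated couplings of cyclic enones, neither shown for this lactone acceptor with catalyst control over an aliphatic aldehyde.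

Step 13
Reactants: 20
Product: 21 3-{(1R)-1-hydroxy-2-[(1R,4aS,5S,6R,8aS)-6-hydroxy-5-(hydroxymethyl)-5,8a-dimethyl-2-methylidenedecahydronaphthalen-1-yl]ethyl}furan-2(5H)-one
Conditions: HF·pyridine, pyridine, THF, 0 °C → rt
Reagents that add atoms: none
Why: fluoride cleavage of the Si–O bond under buffered, non-basic conditions that leave the butenolide, its carbinol and the exocyclic alkene intact.

**Compound list**
1 | (2-bromoallyl)trimethylsilane | C=C(Br)C[Si](C)(C)C | starting material
2 | 3-[(tert-butyldimethylsilyl)oxy]propanal | O=CCCO[Si](C)(C)C(C)(C)C | starting material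
3 | [3-(trimethylsilyl)prop-1-en-2-yl]magnesium bromide (not isolated) | C=C([Mg]Br)C[Si](C)(C)C | intermediate
4 | rac-5-[(tert-butyldimethylsilyl)oxy]-2-[(trimethylsilyl)methyl]pent-1-en-3-ol | C=C(C[Si](C)(C)C)C(O)CCO[Si](C)(C)C(C)(C)C | intermediate
5 | 1-ethoxyvinyl ether (ketene acetal) of alcohol 4 (racemic; not isolated) | C=C(OCC)OC(CCO[Si](C)(C)C(C)(C)C)C(=C)C[Si](C)(C)C | intermediate
6 | ethyl (4Z)-7-[(tert-butyldimethylsilyl)oxy]-4-[(trimethylsilyl)methyl]hept-4-enoate | CCOC(=O)CC/C(C[Si](C)(C)C)=C/CCO[Si](C)(C)C(C)(C)C | intermediate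
7 | (4Z)-7-[(tert-butyldimethylsilyl)oxy]-4-[(trimethylsilyl)methyl]hept-4-enal (not isolated) | O=CCC/C(C[Si](C)(C)C)=C/CCO[Si](C)(C)C(C)(C)C | intermediate
8 | rac-(6Z)-9-[(tert-butyldimethylsilyl)oxy]-2-methyl-6-[(trimethylsilyl)methyl]nona-1,6-dien-3-ol | C=C(C)C(O)CC/C(C[Si](C)(C)C)=C/CCO[Si](C)(C)C(C)(C)C | intermediate
9 | 1-ethoxyvinyl ether (ketene acetal) of alcohol 8 (racemic; not isolated) | C=C(OCC)OC(CC/C(C[Si](C)(C)C)=C/CCO[Si](C)(C)C(C)(C)C)C(C)=C | intermediate
10 | ethyl (4E,8Z)-11-[(tert-butyldimethylsilyl)oxy]-4-methyl-8-[(trimethylsilyl)methyl]undeca-4,8-dienoate | CCOC(=O)CC/C(C)=C/CC/C(C[Si](C)(C)C)=C/CCO[Si](C)(C)C(C)(C)C | intermediate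
11 | (4E,8Z)-11-[(tert-butyldimethylsilyl)oxy]-4-methyl-8-[(trimethylsilyl)methyl]undeca-4,8-dienal | O=CCC/C(C)=C/CC/C(C[Si](C)(C)C)=C/CCO[Si](C)(C)C(C)(C)C | intermediate
12 | (2E,6E,10Z)-13-[(tert-butyldimethylsilyl)oxy]-2,6-dimethyl-10-[(trimethylsilyl)methyl]trideca-2,6,10-trienal | O=C/C(C)=C/CC/C(C)=C/CC/C(C[Si](C)(C)C)=C/CCO[Si](C)(C)C(C)(C)C | intermediate
13 | (2S,3R)-3-[(3E,7Z)-10-[(tert-butyldimethylsilyl)oxy]-3-methyl-7-[(trimethylsilyl)methyl]deca-3,7-dien-1-yl]-2-methyloxirane-2-carbaldehyde (not isolated) | O=C[C@@]1(C)O[C@@H]1CC/C(C)=C/CC/C(C[Si](C)(C)C)=C/CCO[Si](C)(C)C(C)(C)C | intermediate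
14 | [(2R,3R)-3-[(3E,7Z)-10-[(tert-butyldimethylsilyl)oxy]-3-methyl-7-[(trimethylsilyl)methyl]deca-3,7-dien-1-yl]-2-methyloxiran-2-yl]methanol | OC[C@@]1(C)O[C@@H]1CC/C(C)=C/CC/C(C[Si](C)(C)C)=C/CCO[Si](C)(C)C(C)(C)C | intermediate
15 | tert-butyl{[(2R,3R)-3-[(3E,7Z)-10-[(tert-butyldimethylsilyl)oxy]-3-methyl-7-[(trimethylsilyl)methyl]deca-3,7-dien-1-yl]-2-methyloxiran-2-yl]methoxy}diphenylsilane | CC(C)(C)[Si](c2ccccc2)(c3ccccc3)OC[C@@]1(C)O[C@@H]1CC/C(C)=C/CC/C(C[Si](C)(C)C)=C/CCO[Si](C)(C)C(C)(C)C | intermediate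
16 | (1S,2R,4aS,5R,8aS)-5-{2-[(tert-butyldimethylsilyl)oxy]ethyl}-1-{[(tert-butyldiphenylsilyl)oxy]methyl}-1,4a-dimethyl-6-methylidenedecahydronaphthalen-2-ol | C=C1CC[C@@H]2[C@@](C)(CO[Si](c3ccccc3)(c4ccccc4)C(C)(C)C)[C@H](O)CC[C@@]2(C)[C@@H]1CCO[Si](C)(C)C(C)(C)C | intermediate
17 | (1S,2R,4aS,5R,8aS)-1-{[(tert-butyldiphenylsilyl)oxy]methyl}-5-(2-hydroxyethyl)-1,4a-dimethyl-6-methylidenedecahydronaphthalen-2-ol | C=C1CC[C@@H]2[C@@](C)(CO[Si](c3ccccc3)(c4ccccc4)C(C)(C)C)[C@H](O)CC[C@@]2(C)[C@@H]1CCO | intermediate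
18 | 2-[(1R,4aS,5S,6R,8aS)-5-{[(tert-butyldiphenylsilyl)oxy]methyl}-6-hydroxy-5,8a-dimethyl-2-methylidenedecahydronaphthalen-1-yl]acetaldehyde | C=C1CC[C@@H]2[C@@](C)(CO[Si](c3ccccc3)(c4ccccc4)C(C)(C)C)[C@H](O)CC[C@@]2(C)[C@@H]1CC=O | intermediate
19 | furan-2(5H)-one | O=C1OCC=C1 | starting material
20 | 3-{(1R)-2-[(1R,4aS,5S,6R,8aS)-5-{[(tert-butyldiphenylsilyl)oxy]methyl}-6-hydroxy-5,8a-dimethyl-2-methylidenedecahydronaphthalen-1-yl]-1-hydroxyethyl}furan-2(5H)-one | C=C1CC[C@@H]2[C@@](C)(CO[Si](c3ccccc3)(c4ccccc4)C(C)(C)C)[C@H](O)CC[C@@]2(C)[C@@H]1C[C@@H](O)C1=CCOC1=O | intermediate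
21 | 3-{(1R)-1-hydroxy-2-[(1R,4aS,5S,6R,8aS)-6-hydroxy-5-(hydroxymethyl)-5,8a-dimethyl-2-methylidenedecahydronaphthalen-1-yl]ethyl}furan-2(5H)-one | C=C1CC[C@@H]2[C@@](C)(CO)[C@H](O)CC[C@@]2(C)[C@@H]1C[C@@H](O)C1=CCOC1=O | target

**Step count and risks**

Total steps: 13. Longest linear sequence: 13 steps (from 1 and 2; 19 is used as purchased).

The three steps most likely to fail are steps 9, 12 and 7.

Step 9 (bicyclization). The silyloxymethyl group on the epoxide carbon slows ionisation at C4. Opening at C3, hydride or alkyl shifts, or a stop after ring A can compete; other Lewis acids (Et2AlCl, BF3·OEt2) are the first adjustment. The fallback replaces the cationic cascade by a radical one; it sets out from 15 and comes back at 17. Cp2TiCl (trivalent titanium, formed in situ from Cp2TiCl2 (20 mol%), Mn dust, 2,4,6-collidine and Me3SiCl in THF at rt) opens the epoxide homolytically to the tertiary C4 radical, which is indifferent to the neighbouring oxygen. Two 6-endo closures through the same chair–chair arrangement follow, with the larger CH2OTBDPS group expected to take the equatorial site. The resulting C8 radical loses a hydrogen atom to give the exocyclic vinylsilane, the (E)-C17-trimethylsilyl analogue of 16 F2, together with the ring-B endocyclic allylsilane isomer of 16 (C7=C8 double bond, CH2SiMe3 on C8) F3. The mixture is treated with CF3CO2H (CH2Cl2, 0 °C; then K2CO3, MeOH). Ipso-protodesilylation of F2 and SE2′ protodesilylation of F3 pass through the same β-silyl C8 cation and converge on the exocyclic methylene. The primary TBS ether is lost under the same acid, so the product is diol 17.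

Step 12 (new Morita–Baylis–Hillman coupling). The acceptor is β-substituted and sluggish, the aldehyde can self-condense, and the facial bias of the new catalyst is untested; if the (S)-catalyst favours 12S, its enantiomer from D-tert-leucine is used. The fallback uses known chemistry; it sets out from 18 and comes back at 20. Aldol addition of the lithium enolate of 3-(phenylselanyl)oxolan-2-one (LiN(i-Pr)2, THF, −78 °C; 2.5 equiv because of the free C3 hydroxyl) gives the β-hydroxy selenide 3-{2-[(1R,4aS,5S,6R,8aS)-5-{[(tert-butyldiphenylsilyl)oxy]methyl}-6-hydroxy-5,8a-dimethyl-2-methylidenedecahydronaphthalen-1-yl]-1-hydroxyethyl}-3-(phenylselanyl)oxolan-2-one F4 as a diastereomer mixture. Oxidation with 30% H2O2 (CH2Cl2/pyridine, 0 °C) and selenoxide syn-elimination toward the ring CH2, away from the carbinol, gives 20 and its (12S)-epimer 3-{(1S)-2-[(1R,4aS,5S,6R,8aS)-5-{[(tert-butyldiphenylsilyl)oxy]methyl}-6-hydroxy-5,8a-dimethyl-2-methylidenedecahydronaphthalen-1-yl]-1-hydroxyethyl}furan-2(5H)-one F5, which are separated by chromatography.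

Step 7 (organocatalytic epoxidation). A long lipophilic α-methyl enal may give moderate selectivity, and E/Z scrambling through the dienamine can erode the trans/cis ratio. The facial sense on this substrate has to be confirmed; the quinine-derived pseudo-enantiomer or a BINOL-phosphate counter-anion is the first adjustment. The fallback is a hydroxyl-directed epoxidation; it sets out from 12 and comes back at 14. Luche reduction (NaBH4, CeCl3·7H2O, MeOH, 0 °C) gives the allylic alcohol (2E,6E,10Z)-13-[(tert-butyldimethylsilyl)oxy]-2,6-dimethyl-10-[(trimethylsilyl)methyl]trideca-2,6,10-trien-1-ol F1. Sharpless asymmetric epoxidation (Ti(OiPr)4, D-(−)-diisopropyl tartrate, t-BuOOH, 4 Å molecular sieves, CH2Cl2, −20 °C) then oxidises only the allylic-alcohol alkene, and the D-tartrate gives the (2R,3R)-epoxy alcohol 14.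

**Further compounds**
F1 | step 7 | (2E,6E,10Z)-13-[(tert-butyldimethylsilyl)oxy]-2,6-dimethyl-10-[(trimethylsilyl)methyl]trideca-2,6,10-trien-1-ol | OC/C(C)=C/CC/C(C)=C/CC/C(C[Si](C)(C)C)=C/CCO[Si](C)(C)C(C)(C)C
F2 | step 9 | (E)-C17-trimethylsilyl analogue of 16 (exocyclic C8=C17H–SiMe3, silicon trans to C9; all other centres as in 16) | C[Si](C)(C)/C=C1\CC[C@@H]2[C@@](C)(CO[Si](c3ccccc3)(c4ccccc4)C(C)(C)C)[C@H](O)CC[C@@]2(C)[C@@H]1CCO[Si](C)(C)C(C)(C)C
F3 | step 9 | ring-B endocyclic allylsilane isomer of 16 (C7=C8 double bond, CH2SiMe3 on C8; all other centres as in 16) | C[Si](C)(C)CC1=CC[C@@H]2[C@@](C)(CO[Si](c3ccccc3)(c4ccccc4)C(C)(C)C)[C@H](O)CC[C@@]2(C)[C@@H]1CCO[Si](C)(C)C(C)(C)C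
F4 | step 12 | 3-{2-[(1R,4aS,5S,6R,8aS)-5-{[(tert-butyldiphenylsilyl)oxy]methyl}-6-hydroxy-5,8a-dimethyl-2-methylidenedecahydronaphthalen-1-yl]-1-hydroxyethyl}-3-(phenylselanyl)oxolan-2-one (mixture at C12 and C13) | C=C1CC[C@@H]2[C@@](C)(CO[Si](c3ccccc3)(c4ccccc4)C(C)(C)C)[C@H](O)CC[C@@]2(C)[C@@H]1CC(O)C1(CCOC1=O)[Se]c1ccccc1
F5 | step 12 | 3-{(1S)-2-[(1R,4aS,5S,6R,8aS)-5-{[(tert-butyldiphenylsilyl)oxy]methyl}-6-hydroxy-5,8a-dimethyl-2-methylidenedecahydronaphthalen-1-yl]-1-hydroxyethyl}furan-2(5H)-one | C=C1CC[C@@H]2[C@@](C)(CO[Si](c3ccccc3)(c4ccccc4)C(C)(C)C)[C@H](O)CC[C@@]2(C)[C@@H]1C[C@H](O)C1=CCOC1=O
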